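## Retrosynthetic overview

1. Feature: C1–C6, with the C1 methyl, the isopropyl group and the tertiary carbinol C4, are the ten carbons of terpinen-4-ol once its ring alkene is cut. In the seven-membered ring the C6 carbonyl and its two flanking carbons (C5, C7) face a four-carbon unit oxygenated at its second carbon (C8–C9–C10–C1). The bond C1–C5 belongs to both rings.
2. Late disconnections: the C6–O ester (silyl-protected p-coumaric acid); the C6 carbinol from the C6 ketone by hydride delivery from the C4 hydroxyl; C7=C8 by dehydrogenation of the C6 ketone while C9 stays masked as its silyl enol ether.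
3. Key disconnection: C1–C5 and C7–C8 in one operation, an intramolecular (4+3) cycloaddition of the C5–C6–C7 oxyallyl cation with the C8–C9–C10–C1 siloxydiene. Cyclopentane and cycloheptene form in the same step from an acyclic chain.
4. The chain: silylation and ozonolysis of (S)-terpinen-4-ol. The C1 ketone is grown into the diene (C10 and C9 by olefination, C8 and its methyl from EtMgBr). C6 is carried as carboxylate, then as Weinreb amide, and C7 with its chlorine is added last.

Key step: step 9

Numbering used throughout: C1 quaternary ring-fusion carbon (its methyl defines the β face), C2 and C3 cyclopentane CH2, C4 carbinol carbon bearing isopropyl, C5 ring-fusion CH, C6 ester-bearing CH, C7=C8(CH3), C9 ketone, C10 CH2.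

Assumption: commercial (S)-(+)-terpinen-4-ol is used enantiopure (enriched beforehand if the batch requires it); its carbinol carbon has the spatial arrangement of C4 in the target.

## Route

Step 1
Reactants: 1 (S)-(+)-terpinen-4-ol
Product: 2 (S)-terpinen-4-ol triethylsilyl ether
Conditions: Et3SiOTf, 2,6-lutidine, CH2Cl2, 0 °C → rt
Reagents that add atoms: triethylsilyl triflate, CC[Si](CC)(CC)OS(=O)(=O)C(F)(F)F
Why: Silyl triflate silylation of a hindered tertiary alcohol is reliable, leaves C4 untouched, and later blocks lactol formation with the C1 ketone, displacement of the C7 chloride by the C4 oxygen and retro-aldol cleavage of C4–C5.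

Step 2
Reactants: 2 (S)-terpinen-4-ol triethylsilyl ether
Product: 4 (3S)-6-oxo-3-(propan-2-yl)-3-(triethylsilyloxy)heptanal, via secondary ozonide 3 (not isolated)
Conditions: O3, CH2Cl2, −78 °C; then Me2S, −78 °C → rt
Reagents that add atoms: ozone, [O-][O+]=O
Why: Ozonolysis of the only alkene with reductive cleavage of the ozonide opens the cyclohexene to the C1 methyl ketone and the C6 aldehyde without touching the fully substituted C4.

Step 3
Reactants: 4 (3S)-6-oxo-3-(propan-2-yl)-3-(triethylsilyloxy)heptanal
Product: 5 (3S)-6-oxo-3-(propan-2-yl)-3-(triethylsilyloxy)heptanoic acid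
Conditions: NaClO2, NaH2PO4, 2-methyl-2-butene, tBuOH/H2O, 0 °C → rt
Reagents that add atoms: sodium chlorite, [Na+].[O-]Cl=O
Why: The Pinnick oxidation takes only the aldehyde to the acid under buffered conditions that neither enolise C5 nor cleave the tertiary silyl ether, and the carboxylate then shields C6 from carbanions in the next two steps.

Step 4
Reactants: 5 (3S)-6-oxo-3-(propan-2-yl)-3-(triethylsilyloxy)heptanoic acid; 6 diethyl {2-[methoxy(methyl)amino]-2-oxoethyl}phosphonate
Product: 7 (3S,6E)-8-[methoxy(methyl)amino]-6-methyl-8-oxo-3-(propan-2-yl)-3-(triethylsilyloxy)oct-6-enoic acid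
Conditions: NaH, THF, 0 → 50 °C; then cold 0.5 M HCl to pH 4
Reagents that add atoms: none
Why: In this Horner–Wadsworth–Emmons olefination the amide-stabilised phosphonate anion, unlike a β-ketophosphonate anion, is nucleophilic enough for a methyl ketone and should place the longer chain trans to the carbonyl (E), the carboxylate being inert and the minor Z isomer being removed by chromatography.

Step 5
Reactants: 7 (3S,6E)-8-[methoxy(methyl)amino]-6-methyl-8-oxo-3-(propan-2-yl)-3-(triethylsilyloxy)oct-6-enoic acid
Product: 8 (3S,6E)-6-methyl-8-oxo-3-(propan-2-yl)-3-(triethylsilyloxy)dec-6-enoic acid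
Conditions: EtMgBr (3 equiv), THF, −20 → 0 °C; then cold 0.5 M HCl to pH 4
Reagents that add atoms: ethylmagnesium bromide, CC[Mg]Br
Why: In this Weinreb ketone synthesis the first equivalent of EtMgBr only deprotonates the acid, whose carboxylate resists addition, the chelated adduct of the amide stops at the ketone, and 1,4-addition is blocked by the fully substituted C1.

Step 6
Reactants: 8 (3S,6E)-6-methyl-8-oxo-3-(propan-2-yl)-3-(triethylsilyloxy)dec-6-enoic acid
Product: 9 (3S,6E)-N-methoxy-N,6-dimethyl-8-oxo-3-(propan-2-yl)-3-(triethylsilyloxy)dec-6-enamide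
Conditions: MeNHOMe·HCl, EDC·HCl, HOBt, N-methylmorpholine, CH2Cl2, 0 °C → rt
Reagents that add atoms: N,O-dimethylhydroxylamine hydrochloride, CNOC.Cl
Why: Carbodiimide amidation under nearly neutral conditions turns the acid into the acyl donor needed for a single carbenoid addition and leaves the hindered enone and the silyl ether alone.

Step 7
Reactants: 9 (3S,6E)-N-methoxy-N,6-dimethyl-8-oxo-3-(propan-2-yl)-3-(triethylsilyloxy)dec-6-enamide
Product: 10 (3S,6E,8Z)-N-methoxy-N,6-dimethyl-3-(propan-2-yl)-3-(triethylsilyloxy)-8-(triisopropylsilyloxy)deca-6,8-dienamide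
Conditions: iPr3SiOTf, Et3N, CH2Cl2, −78 → 0 °C
Reagents that add atoms: triisopropylsilyl triflate, CC(C)[Si](C(C)C)(C(C)C)OS(=O)(=O)C(F)(F)F
Why: Soft enolisation silylates the ketone oxygen and removes the adjacent proton at C8 rather than a γ proton, should give the Z enol ether as is usual for ethyl ketones under these conditions (so the C8 methyl and the tether both occupy outer diene positions), and does not enolise the less acidic amide.

Step 8
Reactants: 10 (3S,6E,8Z)-N-methoxy-N,6-dimethyl-3-(propan-2-yl)-3-(triethylsilyloxy)-8-(triisopropylsilyloxy)deca-6,8-dienamide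
Product: 11 (4S,7E,9Z)-1-chloro-7-methyl-4-(propan-2-yl)-4-(triethylsilyloxy)-9-(triisopropylsilyloxy)undeca-7,9-dien-2-one
Conditions: ICH2Cl, MeLi·LiBr, THF, −78 °C; then sat. aq NH4Cl
Reagents that add atoms: chloroiodomethane, ClCI
Why: Chloromethyllithium generated in the presence of the substrate adds once to the Weinreb amide (carbenoid homologation to an α-chloroketone), and the step is placed last because a chloromethyl ketone would not survive phosphonate anions, Grignard reagents or enol silylation, whereas both silyl groups are inert at −78 °C.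

Step 9
Reactants: 11 (4S,7E,9Z)-1-chloro-7-methyl-4-(propan-2-yl)-4-(triethylsilyloxy)-9-(triisopropylsilyloxy)undeca-7,9-dien-2-one
Product: 13 trans-fused hydroazulenone (C6 ketone, C9=C10 triisopropylsilyl enol ether, 1β-methyl, 4β-triethylsilyloxy, 4α-isopropyl, 5α-H, 8α-methyl), via oxyallyl cation 12 (not isolated)
Conditions: iPr2NEt, LiClO4 (3 M in Et2O), 0.01 M in 11, 0 °C → rt
Reagents that add atoms: none
Why: Proposed new method: the amine, helped by lithium coordination, enolises 11 at C5 and lithium-assisted loss of chloride from C7 gives the W-shaped oxyallyl cation 12, which adds across the s-cis siloxydiene in one asynchronous event in which the enol ether carbon C8 bonds to the unsubstituted terminus C7 slightly ahead and the enolate carbon C5 closes on the tertiary end C1 of the developing siloxyallyl cation. The closest known reaction type is the intramolecular (4+3) cycloaddition of oxyallyl cations from α-chloroketones with dienes held by a three-atom tether under LiClO4/amine, and what is new is the acyclic 2-siloxydiene partner and the fully substituted diene terminus C1, which becomes a quaternary carbon. The cyclopentane closes through the tether C2–C3–C4 by 5-exo attack of C5 on C1, and the cycloheptene is the cycloaddition ring itself, C5–C6–C7 joined to C8–C9–C10–C1 by the two new bonds. C5 is set by C4, because allylic strain in 12 turns the isopropyl group toward C5–H and the smaller silyloxy oxygen toward the oxyallyl oxygen so that the tether leaves from one face only; C1 is set relative to C5 by the E geometry of C1=C10 (tether outside, methyl inside) together with the extended approach, which the bulky C9 silyloxy group favours by crowding the compact one, and this puts H5 anti to the methyl (trans fusion, methyl cis to the C4 oxygen); C8 follows from the Z enol ether by suprafacial addition and is erased in step 10. Ionisation must outrun loss of silanolate from C4, N-alkylation of the base and Favorskii closure, which the weak hindered amine, the high lithium concentration and the poor leaving group at C4 serve, and the diene must be s-cis, which strain between the C9 silyloxy group and the inside methyl in the s-trans form provides. High dilution suppresses intermolecular capture, and the triisopropylsilyl group is chosen so that it stays on oxygen until C1–C5 is closed.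

Step 10
Reactants: 13 trans-fused hydroazulenone (C6 ketone, C9=C10 triisopropylsilyl enol ether)
Product: 15 cross-conjugated dienone (C6 ketone, C7=C8, C9=C10 triisopropylsilyl enol ether, 4β-triethylsilyloxy, 5α-H, 1β-methyl), via lithium C6–C7 enolate 14 (not isolated)
Conditions: LiN(iPr)2, THF, −78 °C; then PhS(Cl)=NtBu, −78 °C
Reagents that add atoms: none
Why: Kinetic deprotonation should occur at the C7 methylene because C5–H is buried between two quaternary carbons (so C5 is not epimerised and silanolate is not expelled), sulfur should add anti to the C8 methyl and hence syn to H8, and the syn elimination of the Mukaiyama dehydrogenation can then only give C7=C8 while C9 stays masked.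

Step 11
Reactants: 15 cross-conjugated dienone
Product: 16 4β-hydroxy-7-ene-6,9-dione (5α-H, 1β-methyl, 4α-isopropyl)
Conditions: HF·pyridine, THF, 0 °C → rt
Reagents that add atoms: none
Why: Fluoride-driven desilylation under weakly acidic conditions frees the C4 hydroxyl and the C9 enol, which ketonises by protonation at C10 to the conjugated enedione, and the absence of base avoids retro-aldol cleavage of C4–C5, dehydration and epimerisation at C5.

Step 12
Reactants: 16 4β-hydroxy-7-ene-6,9-dione
Product: 17 4β,6α-dihydroxy-7-en-9-one
Conditions: Me4NBH(OAc)3, MeCN/AcOH (1:1), −30 °C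
Reagents that add atoms: none
Why: In this Evans–Saksena reduction the C4 hydroxyl exchanges onto boron and delivers hydride to the β face of C6 through a six-membered transition state, which overrides the shielding of that face by the C1 methyl and sets 6α-OH, whereas the remote C9 enone has no directing group and is not reduced by a triacetoxyborohydride.

Step 13
Reactants: 18 p-coumaric acid
Product: 20 (E)-3-[4-(tert-butyldimethylsilyloxy)phenyl]prop-2-enoic acid, via bis-silyl derivative 19 (not isolated)
Conditions: tBuMe2SiCl, imidazole, DMF, rt; then AcOH/THF/H2O, rt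
Reagents that add atoms: tert-butyldimethylsilyl chloride, CC(C)(C)[Si](C)(C)Cl
Why: Standard silylation of phenol and acid followed by selective hydrolysis of the far more labile silyl ester keeps the phenol protected so that it cannot compete as an acyl acceptor.

Step 14
Reactants: 17 4β,6α-dihydroxy-7-en-9-one; 20 (E)-3-[4-(tert-butyldimethylsilyloxy)phenyl]prop-2-enoic acid
Product: 21 6α-[(E)-4-(tert-butyldimethylsilyloxy)cinnamoyloxy]-4β-hydroxy-7-en-9-one
Conditions: EDC·HCl, DMAP, CH2Cl2, rt
Reagents that add atoms: none
Why: The Steglich esterification acylates only the secondary allylic C6 hydroxyl, the tertiary C4 hydroxyl being inert under these conditions, and C6 keeps its configuration because its C–O bond is not broken.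

Step 15
Reactants: 21 6α-[(E)-4-(tert-butyldimethylsilyloxy)cinnamoyloxy]-4β-hydroxy-7-en-9-one
Product: 22 CNP0310968.1, (3R,3aS,4S,8aR)-3-hydroxy-6,8a-dimethyl-7-oxo-3-(propan-2-yl)-1,2,3,3a,4,7,8,8a-octahydroazulen-4-yl (E)-3-(4-hydroxyphenyl)prop-2-enoate
Conditions: HF·pyridine, pyridine/THF, 0 °C
Reagents that add atoms: none
Why: Aryl silyl ethers are cleaved quickly by HF·pyridine, conditions under which the cinnamate, the γ-acyloxy enone and the tertiary alcohol are stable, so no stereocentre is touched.

## Compound list

1 | (S)-(+)-terpinen-4-ol | CC1=CC[C@](O)(C(C)C)CC1 | starting material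
2 | (S)-terpinen-4-ol triethylsilyl ether | CC1=CC[C@](O[Si](CC)(CC)CC)(C(C)C)CC1 | intermediate
3 | secondary ozonide of 2 (1,2,4-trioxolane bridging C1 and C6) | CC12CC[C@@](O[Si](CC)(CC)CC)(C(C)C)CC(OO1)O2 | intermediate
4 | (3S)-6-oxo-3-(propan-2-yl)-3-(triethylsilyloxy)heptanal | CC(=O)CC[C@@](O[Si](CC)(CC)CC)(C(C)C)CC=O | intermediate
5 | (3S)-6-oxo-3-(propan-2-yl)-3-(triethylsilyloxy)heptanoic acid | CC(=O)CC[C@@](O[Si](CC)(CC)CC)(C(C)C)CC(=O)O | intermediate
6 | diethyl {2-[methoxy(methyl)amino]-2-oxoethyl}phosphonate | CCOP(=O)(CC(=O)N(C)OC)OCC | starting material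
7 | (3S,6E)-8-[methoxy(methyl)amino]-6-methyl-8-oxo-3-(propan-2-yl)-3-(triethylsilyloxy)oct-6-enoic acid | CON(C)C(=O)/C=C(\C)CC[C@@](O[Si](CC)(CC)CC)(C(C)C)CC(=O)O | intermediate
8 | (3S,6E)-6-methyl-8-oxo-3-(propan-2-yl)-3-(triethylsilyloxy)dec-6-enoic acid | CCC(=O)/C=C(\C)CC[C@@](O[Si](CC)(CC)CC)(C(C)C)CC(=O)O | intermediate
9 | (3S,6E)-N-methoxy-N,6-dimethyl-8-oxo-3-(propan-2-yl)-3-(triethylsilyloxy)dec-6-enamide | CCC(=O)/C=C(\C)CC[C@@](O[Si](CC)(CC)CC)(C(C)C)CC(=O)N(C)OC | intermediate
10 | (3S,6E,8Z)-N-methoxy-N,6-dimethyl-3-(propan-2-yl)-3-(triethylsilyloxy)-8-(triisopropylsilyloxy)deca-6,8-dienamide | C/C=C(O[Si](C(C)C)(C(C)C)C(C)C)/C=C(\C)CC[C@@](O[Si](CC)(CC)CC)(C(C)C)CC(=O)N(C)OC | intermediate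
11 | (4S,7E,9Z)-1-chloro-7-methyl-4-(propan-2-yl)-4-(triethylsilyloxy)-9-(triisopropylsilyloxy)undeca-7,9-dien-2-one | ClCC(=O)C[C@](O[Si](CC)(CC)CC)(C(C)C)CC/C(C)=C/C(O[Si](C(C)C)(C(C)C)C(C)C)=C/C | intermediate
12 | W-shaped C5–C6–C7 oxyallyl cation (zwitterion) with tethered siloxydiene | [CH2+]/C([O-])=C/[C@](O[Si](CC)(CC)CC)(C(C)C)CC/C(C)=C/C(O[Si](C(C)C)(C(C)C)C(C)C)=C/C | intermediate
13 | trans-fused cycloadduct: C6 ketone, C9=C10 triisopropylsilyl enol ether, 1β-methyl, 4β-triethylsilyloxy, 4α-isopropyl, 5α-H, 8α-methyl | C[C@@H]1CC(=O)[C@@H]2[C@](C)(CC[C@@]2(O[Si](CC)(CC)CC)C(C)C)C=C1O[Si](C(C)C)(C(C)C)C(C)C | intermediate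
14 | lithium C6–C7 enolate of 13 | [Li+].C[C@@H]1C=C([O-])[C@@H]2[C@](C)(CC[C@@]2(O[Si](CC)(CC)CC)C(C)C)C=C1O[Si](C(C)C)(C(C)C)C(C)C | intermediate
15 | dienone: C6 ketone, C7=C8, C9=C10 triisopropylsilyl enol ether, 4β-triethylsilyloxy | CC1=CC(=O)[C@@H]2[C@](C)(CC[C@@]2(O[Si](CC)(CC)CC)C(C)C)C=C1O[Si](C(C)C)(C(C)C)C(C)C | intermediate
16 | 4β-hydroxy-7-ene-6,9-dione | CC1=CC(=O)[C@@H]2[C@](C)(CC[C@@]2(O)C(C)C)CC1=O | intermediate
17 | 4β,6α-dihydroxy-7-en-9-one | CC1=C[C@H](O)[C@@H]2[C@](C)(CC[C@@]2(O)C(C)C)CC1=O | intermediate
18 | p-coumaric acid | OC(=O)/C=C/c1ccc(O)cc1 | starting material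
19 | tert-butyldimethylsilyl (E)-3-[4-(tert-butyldimethylsilyloxy)phenyl]prop-2-enoate | CC(C)(C)[Si](C)(C)OC(=O)/C=C/c1ccc(O[Si](C)(C)C(C)(C)C)cc1 | intermediate
20 | (E)-3-[4-(tert-butyldimethylsilyloxy)phenyl]prop-2-enoic acid | OC(=O)/C=C/c1ccc(O[Si](C)(C)C(C)(C)C)cc1 | intermediate
21 | 6α-[(E)-4-(tert-butyldimethylsilyloxy)cinnamoyloxy]-4β-hydroxy-7-en-9-one | CC1=C[C@H](OC(=O)/C=C/c2ccc(O[Si](C)(C)C(C)(C)C)cc2)[C@@H]2[C@](C)(CC[C@@]2(O)C(C)C)CC1=O | intermediate
22 | CNP0310968.1 | CC1=C[C@H](OC(=O)/C=C/c2ccc(O)cc2)[C@@H]2[C@](C)(CC[C@@]2(O)C(C)C)CC1=O | target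

## Step count

Total step count: 15.
Longest linear sequence: 14 (steps 1–12, 14 and 15; step 13 is the side branch).

## Steps most likely to fail

**1. Step 9.**
- Failure before any C–C bond forms: enolisation at C5 may be followed by loss of silanolate from C4, by Favorskii-type closure, or by a 1,2-shift from C4 toward the cationic C5.
- Failure of ring closure: the silyl group may be lost after the first bond forms, or closure may occur through the enolate oxygen.
- Failure of stereocontrol: the compact approach or poor facial selectivity relative to C4 may give fusion isomers. A product that differs only at C5 could be converged by mild amine equilibration. One that differs at C1 could not.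
- Fallback (known chemistry, the rings closed one after the other), from 8 back to 16: activation of enone acid 8 with pivaloyl chloride/iPr2NEt and an isothiourea catalyst (HyperBTM, the enantiomer matched to C4) brings about an intramolecular Michael addition–lactonisation through the C5 ammonium enolate. This should give the cis-fused enol lactone F1, in which C1–C5 is already made. iBu2AlH at −78 °C opens it to the keto aldehyde F2, whose C5 is equilibrated with Et3N so that the formyl group stands cis to the two smaller neighbours (C1 methyl, C4 oxygen). CH2=CHMgBr at −78 °C adds to the aldehyde only and gives the allylic alcohol F3, both C6 epimers being carried on. α-Methylenation at C8 (paraformaldehyde, iPr2NH·CF3CO2H, THF, reflux) gives the isopropenyl ketone F4. Ring-closing metathesis with the second-generation Hoveyda–Grubbs catalyst closes C7=C8 to the hydroxy enone F5. Dess–Martin oxidation gives the silylated enedione F6, and HF·pyridine leads back to 16.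

**2. Step 12.**
- The hindered tertiary hydroxyl may exchange onto boron slowly, so that undirected attack from the open α face or reduction at C9 competes.
- The β-hydroxy ketone may dehydrate in the acidic medium.
- Fallback (inversion instead of direction), from 15 back to 22: in dienone 15 C9 is still masked and C4 still silylated. iBu2AlH (toluene, −78 °C) should attack C6 from the open α face and give the 6β-alcohol F7. Mitsunobu esterification with acid 20 (PPh3, DIAD, toluene) inverts C6 and gives the fully silylated 6α-ester F8. HF·pyridine then removes all three silyl groups and gives 22 directly.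

**3. Step 4.**
- The stabilised anion may add sluggishly to an enolisable methyl ketone that carries a carboxylate.
- Discrimination between the methyl group and the CH2 chain may be weak, which erodes the alkene geometry that step 9 copies into C1.
- Fallback (alkynylation and rearrangement instead of olefination), from 5 back to 8: excess 1-butynyllithium (1-butyne, nBuLi, THF, −78 → 0 °C) adds to the ketone of the lithium carboxylate of 5 and gives the tertiary propargylic alcohol F9 (both carbinol epimers). A Meyer–Schuster rearrangement (Ph3PAuNTf2, MeOH, toluene) then gives enone acid 8 directly under equilibrating conditions, which favour the isomer with the smaller methyl cis to the acyl group. The other isomer is separated and resubmitted.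

## Further compounds

F1 | step 9 | cis-fused enol lactone (C6 lactone carbonyl, O bound to C9, C9=C10, 5β-H) | CCC1=C[C@@]2(C)CC[C@@](O[Si](CC)(CC)CC)(C(C)C)[C@H]2C(=O)O1
F2 | step 9 | cyclopentane keto aldehyde (C6 formyl on C5, 2-oxobutyl on C1, 5α-H) | CCC(=O)C[C@@]1(C)CC[C@@](O[Si](CC)(CC)CC)(C(C)C)[C@@H]1C=O
F3 | step 9 | C6 vinyl carbinol (both C6 epimers) | CCC(=O)C[C@@]1(C)CC[C@@](O[Si](CC)(CC)CC)(C(C)C)[C@@H]1C(O)C=C
F4 | step 9 | isopropenyl ketone with C6 vinyl carbinol | CC(=C)C(=O)C[C@@]1(C)CC[C@@](O[Si](CC)(CC)CC)(C(C)C)[C@@H]1C(O)C=C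
F5 | step 9 | 6-hydroxy-4β-triethylsilyloxy-7-en-9-one (both C6 epimers) | CC1=CC(O)[C@@H]2[C@](C)(CC[C@@]2(O[Si](CC)(CC)CC)C(C)C)CC1=O
F6 | step 9 | 4β-triethylsilyloxy-7-ene-6,9-dione | CC1=CC(=O)[C@@H]2[C@](C)(CC[C@@]2(O[Si](CC)(CC)CC)C(C)C)CC1=O
F7 | step 12 | 6β-alcohol of 15 | CC1=C[C@@H](O)[C@@H]2[C@](C)(CC[C@@]2(O[Si](CC)(CC)CC)C(C)C)C=C1O[Si](C(C)C)(C(C)C)C(C)C
F8 | step 12 | fully silylated 6α-coumarate | CC1=C[C@H](OC(=O)/C=C/c2ccc(O[Si](C)(C)C(C)(C)C)cc2)[C@@H]2[C@](C)(CC[C@@]2(O[Si](CC)(CC)CC)C(C)C)C=C1O[Si](C(C)C)(C(C)C)C(C)C
F9 | step 4 | (3S)-6-hydroxy-6-methyl-3-(propan-2-yl)-3-(triethylsilyloxy)dec-7-ynoic acid | CCC#CC(C)(O)CC[C@@](O[Si](CC)(CC)CC)(C(C)C)CC(=O)O
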